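**Retrosynthetic overview**

- Target 9 (5-hydroxy-2-pentadecylchromone) is traced back to 5-fluoro-2-pentadecylchromone 5 by exchange of the C5 fluoride for hydroxyl, a substitution activated by the ortho C4 carbonyl.
- 5 is cut at C3–C4 and at O1–C8a into heptadecan-2-one 1 and 2,6-difluorobenzoyl chloride 2.
- The feature used: C4 sits on C4a, and both carbons ortho to C4a (C8a and C5) carry oxygen in the target. A 2,6-difluorobenzoyl unit therefore supplies C4 and ring A with two equivalent, carbonyl-activated leaving groups, one for the ring oxygen O1 and one for the C5 hydroxyl.
- Ring order: benzene ring A is purchased, and the pyranone ring is closed in step 1. The target has no stereocentre.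

Key step: step 1

Remark: chromone numbering (O1, C2, C3, C4, C4a, C5 to C8, C8a) is used throughout.

**Route**

Step 1
Reactants: 1 heptadecan-2-one; 2 2,6-difluorobenzoyl chloride
Product: 5 5-fluoro-2-pentadecyl-4H-chromen-4-one, via lithium heptadec-1-en-2-olate 3 (not isolated), via 1-(2,6-difluorophenyl)octadecane-1,3-dione 4 (not isolated)
Conditions: LiN(SiMe3)2 (2.2 equiv), THF, −78 °C, 1 added slowly in THF; then 2 (1.0 equiv), −78 °C to rt; then DMF added, 80 °C; aq. NH4Cl work-up
Reagents that add atoms: none
Why: LiN(SiMe3)2 removes a methyl proton of 1 under kinetic control to give enolate 3, which attacks the acyl chloride carbon of 2 (addition–elimination, a crossed Claisen-type C-acylation) and forms C3–C4; diketone 4 is deprotonated at once by the second equivalent of base, which shields it from a second acylation. On heating with DMF the chelated lithium diketonate opens up, its oxygen on the chain-bearing carbon (the future O1) adds to a fluorine-bearing ortho carbon, and the Meisenheimer adduct, stabilised by the aroyl carbonyl, loses fluoride to form O1–C8a (intramolecular nucleophilic aromatic substitution). The pyranone ring closes as a six-membered ring by addition–elimination at a trigonal arene carbon, counted as 6-exo-trig onto the C8–C8a bond. The closest known reaction type is the tandem C-acylation of ketone enolates with 2-fluorobenzoyl chlorides followed by fluoride displacement to chromones. No stereocentre is formed. The step needs methyl-side over methylene-side enolisation, which the hindered amide base at −78 °C and addition of the ketone to the base should secure, and C- over O-acylation, which the lithium counter-ion in THF favours; the two fluorines of 2 are equivalent by symmetry, so either closure gives 5 and leaves the other fluorine at C5.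

Step 2
Reactants: 5 5-fluoro-2-pentadecyl-4H-chromen-4-one; 6 2-(methylsulfonyl)ethanol
Product: 9 5-hydroxy-2-pentadecyl-4H-chromen-4-one, via sodium 2-(methylsulfonyl)ethanolate 7 (not isolated), via 5-[2-(methylsulfonyl)ethoxy]-2-pentadecyl-4H-chromen-4-one 8 (not isolated)
Conditions: 6 (1.5 equiv), NaH (3 equiv), DMF–THF, 0 °C to rt; 1 M HCl work-up
Reagents that add atoms: none
Why: NaH converts 6 into alkoxide 7, which displaces the C5 fluoride ortho to the C4 carbonyl by nucleophilic aromatic substitution to give ether 8, and excess NaH then removes a proton next to the sulfone so that E1cB elimination releases the phenoxide of 9 and methyl vinyl sulfone, a known one-pot conversion of activated aryl fluorides into phenols.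

**Compound list**

1 | heptadecan-2-one | CCCCCCCCCCCCCCCC(C)=O | starting material
2 | 2,6-difluorobenzoyl chloride | O=C(Cl)c1c(F)cccc1F | starting material
3 | lithium heptadec-1-en-2-olate (kinetic enolate of 1) | C=C([O-])CCCCCCCCCCCCCCC.[Li+] | intermediate
4 | 1-(2,6-difluorophenyl)octadecane-1,3-dione (present in the flask as its lithium enolate) | CCCCCCCCCCCCCCCC(=O)CC(=O)c1c(F)cccc1F | intermediate
5 | 5-fluoro-2-pentadecyl-4H-chromen-4-one | CCCCCCCCCCCCCCCc1cc(=O)c2c(F)cccc2o1 | intermediate
6 | 2-(methylsulfonyl)ethanol | CS(=O)(=O)CCO | starting material
7 | sodium 2-(methylsulfonyl)ethanolate | CS(=O)(=O)CC[O-].[Na+] | intermediate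
8 | 5-[2-(methylsulfonyl)ethoxy]-2-pentadecyl-4H-chromen-4-one | CCCCCCCCCCCCCCCc1cc(=O)c2c(OCCS(C)(=O)=O)cccc2o1 | intermediate
9 | 5-hydroxy-2-pentadecyl-4H-chromen-4-one | CCCCCCCCCCCCCCCc1cc(=O)c2c(O)cccc2o1 | target

**Totals**

Total step count: 2. Longest linear sequence: 2 steps.

**Steps most likely to fail**

The route has only two steps, so both are listed, in order of risk.

1. Step 1 (key step). Three processes may interfere:
   - Enolisation may leak to the methylene side, or the enolate may equilibrate through unreacted ketone, which would put the chain on C3.
   - The enolate or the diketonate may be acylated on oxygen or a second time.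
   - The ring closure may stall at the chelated lithium diketonate.

   Fallback: it sets out from 2 and comes back at 5. Compound 2 is converted with MeMgBr and catalytic Fe(acac)3 in THF at −78 °C into 1-(2,6-difluorophenyl)ethanone F1 (also a catalogue compound), a ketone with a single enolisable position. Its lithium enolate (LiN(SiMe3)2, THF, −78 °C, two equivalents of enolate per acid chloride) is acylated with purchased hexadecanoyl chloride F2. This should give the same diketone 4, here isolated after acidic work-up, and 4 is then closed to 5 with K2CO3 in DMF at 80–100 °C. The acylation now forms C2–C3 instead of C3–C4, so the side of enolisation is no longer in question, and acylation and ring closure are run as separate operations.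

2. Step 2. The alkoxide may add to C2 of the pyranone and open the ring, or the base may deprotonate the chain CH2 next to C2, in competition with displacement at C5. The displacement itself may be slow because the C4 carbonyl is part of a vinylogous ester and activates only moderately.

   Fallback: it sets out from 1 and comes back at 9. The C5 oxygen is brought in as a methyl ether from the start. Compound 1 is put through the conditions of step 1 with purchased 2-fluoro-6-methoxybenzoyl chloride F3. Enolate 3 should be acylated to 1-(2-fluoro-6-methoxyphenyl)octadecane-1,3-dione F4, whose single fluoride is displaced on heating to give 5-methoxy-2-pentadecyl-4H-chromen-4-one F5. BBr3 in CH2Cl2 (−78 °C to 0 °C) then cleaves the methyl ether, helped by chelation of boron between the C5 oxygen and the C4 carbonyl, and should give 9 after aqueous work-up.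

**Further compounds**

F1 | step 1 | 1-(2,6-difluorophenyl)ethanone | CC(=O)c1c(F)cccc1F
F2 | step 1 | hexadecanoyl chloride | CCCCCCCCCCCCCCCC(Cl)=O
F3 | step 2 | 2-fluoro-6-methoxybenzoyl chloride | COc1cccc(F)c1C(Cl)=O
F4 | step 2 | 1-(2-fluoro-6-methoxyphenyl)octadecane-1,3-dione | CCCCCCCCCCCCCCCC(=O)CC(=O)c1c(F)cccc1OC
F5 | step 2 | 5-methoxy-2-pentadecyl-4H-chromen-4-one | CCCCCCCCCCCCCCCc1cc(=O)c2c(OC)cccc2o1
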